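Ring A is not joined to ring B as a finished arene. It is grown from a five-membered ring. The disconnection removes C3, the bromine-bearing carbon lodged between the ether carbon C2 and C4 and meta to the C1 hydroxyl. This contracts ring A to a cyclopentenone that already carries the ring B oxygen. In the forward direction a CBr2 unit is added across the enone C=C bond, and the strained dibromobicyclo[3.1.0]hexanone opens and sheds HBr. This single operation creates the six-membered ring, its aromaticity, the free phenol and the C3 bromine of the crowded 1,2,3-pattern. The precursor is 2-(2,4-dibromophenoxy)cyclopent-2-en-1-one, made from cyclopentenone oxide and 2,4-dibromophenol. The C5 bromine follows by sterically controlled borylation.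

Key step: step 3

Remark on numbering: ring A is C1 (OH), C2 (OAr), C3 (Br), C4 (H), C5 (Br), C6 (H) and ring B is the 2,4-dibromophenyl ring. The cyclopentenone carbons carry the ring A numbers they become (C1 carbonyl, C2 aryloxy carbon, C4 the beta CH, C5 and C6 the two CH2 groups). Chiral intermediates are racemic and one enantiomer is drawn.

Remark on the CBr2 source: it is taken from tribromoacetic acid under base-free conditions. Hydroxide or alkoxide would enolise the enone, which offers a second C=C bond (C1=C6) for insertion. It would also hold the product as a phenoxide that the carbene can formylate.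

Step 1
Reactants: 1 cyclopent-2-en-1-one
Product: 2 rac-2,3-epoxycyclopentan-1-one (6-oxabicyclo[3.1.0]hexan-2-one, epoxide cis-fused)
Conditions: 30% aq H2O2, NaOH (cat.), MeOH, 0 °C
Reagents that add atoms: hydrogen peroxide, OO
Why: Weitz-Scheffer nucleophilic epoxidation, in which hydroperoxide adds to the beta carbon and the enolate displaces hydroxide; the two new stereocentres can only be cis on the small ring, are racemic, and are erased in step 2.

Step 2
Reactants: 2 rac-2,3-epoxycyclopentan-1-one; 3 2,4-dibromophenol
Product: 5 2-(2,4-dibromophenoxy)cyclopent-2-en-1-one, via trans-hydroxy ketone 4 (not isolated)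
Conditions: Cs2CO3 (0.2 equiv), DMF, 60 °C
Reagents that add atoms: none
Why: This is the established aryloxyenone synthesis from alpha,beta-epoxy ketones, in which the phenoxide attacks the carbonyl-activated alpha carbon by SN2 with inversion (hence trans 4) and E1cB loss of water then removes both stereocentres and regenerates the base, so a catalytic amount should suffice.

Step 3
Reactants: 5 2-(2,4-dibromophenoxy)cyclopent-2-en-1-one; 6 tribromoacetic acid
Product: 9 3-bromo-2-(2,4-dibromophenoxy)phenol, via dibromobicyclohexanone 7 (not isolated), via bromocyclohexadienone 8 (not isolated)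
Conditions: 6 (4 equiv), NaH (4 equiv), DME, 0 °C; add 5, 60 °C, then reflux
Reagents that add atoms: none
Why: Sodium tribromoacetate, made in the flask, loses CO2 on warming and releases the tribromomethyl anion and from it dibromocarbene in a medium free of hydroxide and alkoxide; the anion adds to the unsubstituted C4 of 5 and the C2 enolate expels bromide in a 3-exo-tet closure, or the carbene adds directly to the aryloxy-enriched C2=C4 bond, and either channel forms C2-C3 and C3-C4 and ends at 7. At the higher temperature the endo bromide of 7 departs while the shared C2-C4 bond opens in the allowed two-electron disrotatory sense, so ring A closes by electrocyclic ring expansion of the cyclopropane and not by cyclisation of a chain; the allyl cation is supported at C2 by the aryloxy lone pair, loses the C5 proton to give 8, and 8 enolises to 9 while a second equivalent of the salt takes up the HBr. The closest known reaction type is the gem-dihalocyclopropanation of cyclopentenones (Michael-initiated ring closure or carbene addition) followed by ring-opening aromatisation of the 6,6-dihalobicyclo[3.1.0]hexan-2-ones to meta-halophenols. The two stereocentres of 7 can only be cis because of the ring fusion, are racemic and vanish in 9, so nothing stereochemical has to be controlled. The step needs site selectivity, with the carbon entering between C2 and C4 and not between C1 and C6, and since no base present can enolise the ketone, C2=C4 is the only C=C bond on offer. It also needs one bromine to be retained, which aromatisation by loss of exactly one HBr secures, and it needs 9 to survive, which is helped by keeping it mostly as the neutral phenol, a poor partner for Reimer-Tiemann attack.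

Step 4
Reactants: 9 3-bromo-2-(2,4-dibromophenoxy)phenol
Product: 10 1-bromo-2-(2,4-dibromophenoxy)-3-methoxybenzene
Conditions: MeI, K2CO3, acetone, 40 °C
Reagents that add atoms: iodomethane, CI
Why: Williamson O-methylation of an acidic phenol; the cap prevents O-borylation in step 5 and stops CuBr2 from brominating a free phenol ortho or para to oxygen.

Step 5
Reactants: 10 1-bromo-2-(2,4-dibromophenoxy)-3-methoxybenzene
Product: 12 1,5-dibromo-2-(2,4-dibromophenoxy)-3-methoxybenzene, via C5 pinacol boronate 11 (not isolated)
Conditions: [Ir(OMe)(cod)]2 (1.5 mol %), dtbpy (3 mol %), B2pin2 (1.0 equiv), THF, 80 °C; evaporate; CuBr2 (3 equiv), MeOH/THF/H2O, 80 °C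
Reagents that add atoms: CuBr2, [Cu+2].[Br-].[Br-]; bis(pinacolato)diboron, CC1(C)OB(OC1(C)C)B1OC(C)(C)C(C)(C)O1 (its boron is carried only by 11)
Why: Iridium-catalysed arene C-H borylation is ruled by sterics and tolerates C-Br bonds, C5-H of ring A is the only C-H bond with no ortho neighbour (C4-H and C6-H flank Br and OMe, and all three ring B hydrogens flank Br or O), and the crude boronate should undergo the established one-pot CuBr2 bromodeboronation at that same carbon.

Step 6
Reactants: 12 1,5-dibromo-2-(2,4-dibromophenoxy)-3-methoxybenzene
Product: 14 3,5-dibromo-2-(2,4-dibromophenoxy)phenol, via aryloxydibromoborane 13 (not isolated)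
Conditions: BBr3 (3 equiv), CH2Cl2, -78 °C to rt; then H2O, 0 °C
Reagents that add atoms: none
Why: Lewis-acid cleavage of an aryl methyl ether, in which BBr3 binds the methoxy oxygen, bromide takes the methyl carbon by SN2 to give 13 and water hydrolyses the B-O bond; the diaryl ether offers no sp3 carbon to attack and the aryl bromides are inert.

Compound list
1 | cyclopent-2-en-1-one | O=C1CCC=C1 | starting material
2 | rac-2,3-epoxycyclopentan-1-one (6-oxabicyclo[3.1.0]hexan-2-one, cis-fused) | O=C1CC[C@@H]2O[C@H]12 | intermediate
3 | 2,4-dibromophenol | Oc1ccc(Br)cc1Br | starting material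
4 | rac-trans-2-(2,4-dibromophenoxy)-3-hydroxycyclopentan-1-one (not isolated) | O=C1CC[C@H](O)[C@H]1Oc1ccc(Br)cc1Br | intermediate
5 | 2-(2,4-dibromophenoxy)cyclopent-2-en-1-one | O=C1CCC=C1Oc1ccc(Br)cc1Br | intermediate
6 | tribromoacetic acid | OC(=O)C(Br)(Br)Br | starting material
7 | rac-6,6-dibromo-1-(2,4-dibromophenoxy)bicyclo[3.1.0]hexan-2-one, cis-fused (not isolated) | O=C1CC[C@@H]2C(Br)(Br)[C@]12Oc1ccc(Br)cc1Br | intermediate
8 | 3-bromo-2-(2,4-dibromophenoxy)cyclohexa-2,4-dien-1-one (not isolated) | O=C1CC=CC(Br)=C1Oc1ccc(Br)cc1Br | intermediate
9 | 3-bromo-2-(2,4-dibromophenoxy)phenol | Oc1cccc(Br)c1Oc1ccc(Br)cc1Br | intermediate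
10 | 1-bromo-2-(2,4-dibromophenoxy)-3-methoxybenzene | COc1cccc(Br)c1Oc1ccc(Br)cc1Br | intermediate
11 | 2-[3-bromo-4-(2,4-dibromophenoxy)-5-methoxyphenyl]-4,4,5,5-tetramethyl-1,3,2-dioxaborolane (not isolated) | COc1cc(B2OC(C)(C)C(C)(C)O2)cc(Br)c1Oc1ccc(Br)cc1Br | intermediate
12 | 1,5-dibromo-2-(2,4-dibromophenoxy)-3-methoxybenzene | COc1cc(Br)cc(Br)c1Oc1ccc(Br)cc1Br | intermediate
13 | dibromo[3,5-dibromo-2-(2,4-dibromophenoxy)phenoxy]borane (not isolated) | BrB(Br)Oc1cc(Br)cc(Br)c1Oc1ccc(Br)cc1Br | intermediate
14 | 3,5-dibromo-2-(2,4-dibromophenoxy)phenol | Oc1cc(Br)cc(Br)c1Oc1ccc(Br)cc1Br | target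

Total step count: 6. Longest linear sequence: 6 (1 to 14).

Steps most likely to fail

Step 3.
- What may go wrong: The donor- and acceptor-substituted double bond may take up the CBr2 unit so slowly that the carbene is lost to self-destruction. The tribromomethyl anion may add to the carbonyl group instead. The cyclopropane may open incompletely. The product may be eroded by further carbene.
- Fallback, from 5 back to 10: The ketone is masked, so that the alkene becomes a plain aryl enol ether with no enolisable position. TMSOTf-catalysed ketalisation with MeOSiMe3 (CH2Cl2, -78 °C) should give 2-(2,4-dibromophenoxy)cyclopent-2-en-1-one dimethyl ketal F1 without moving the double bond. Ordinary phase-transfer dibromocyclopropanation (CHBr3, 50% aq NaOH, BnEt3NCl, 0 °C) should then give rac-6,6-dibromo-1-(2,4-dibromophenoxy)-2,2-dimethoxybicyclo[3.1.0]hexane F2. Heating F2 in toluene opens the same C2-C4 bond, and the diene ketal aromatises by loss of HBr and methanol. This rejoins the route at 10 and makes step 4 unnecessary.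

Step 2.
- What may go wrong: Base-induced isomerisation of the epoxy ketone to the enol of the 1,2-dione may outrun attack by the weakly nucleophilic, ortho-hindered phenoxide. Dehydration of 4 may also stall.
- Fallback, from 3 back to 5: The epoxide is avoided. Compound 3 is alkylated with purchased 2-chlorocyclopentanone (K2CO3, NaI cat., acetone, reflux) to give rac-2-(2,4-dibromophenoxy)cyclopentan-1-one F3. Soft enolisation toward the more acidic aryloxy-bearing carbon (TMSOTf, Et3N, CH2Cl2, 0 °C) gives [2-(2,4-dibromophenoxy)cyclopent-1-en-1-yl]oxy(trimethyl)silane F4. Saegusa-Ito oxidation (Pd(OAc)2, MeCN, rt, no phosphine, so that the C-Br bonds stay untouched) places the double bond between C2 and C4.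

Step 5.
- What may go wrong: The borylation may stall or spread to ring B. In the copper stage, protodeboronation or electrophilic bromination of the anisole ring may compete.
- Fallback, from 10 back to 12: Steric control is replaced by a removable amino director. Nitration (HNO3, AcOH) should strike the methoxy-activated ring A para to OMe and give 2-bromo-3-(2,4-dibromophenoxy)-4-methoxy-1-nitrobenzene F5. Reduction with Fe and NH4Cl in aqueous EtOH keeps the C-Br bonds and gives 2-bromo-3-(2,4-dibromophenoxy)-4-methoxyaniline F6. NBS (MeCN, 0 °C) can only brominate the one free position ortho to nitrogen, C5, giving 2,6-dibromo-3-(2,4-dibromophenoxy)-4-methoxyaniline F7. Hydrodediazoniation (t-BuONO, THF, 60 °C) then removes the amino group.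
- Why nitration selectivity is not critical: A share of nitration at C6 would do no harm. That amine also has C5 as its only open ortho or para site and converges on 12.

Further compounds
F1 | step 3 | 2-(2,4-dibromophenoxy)cyclopent-2-en-1-one dimethyl ketal | COC1(OC)CCC=C1Oc1ccc(Br)cc1Br
F2 | step 3 | rac-6,6-dibromo-1-(2,4-dibromophenoxy)-2,2-dimethoxybicyclo[3.1.0]hexane | COC1(OC)CC[C@@H]2C(Br)(Br)[C@]12Oc1ccc(Br)cc1Br
F3 | step 2 | rac-2-(2,4-dibromophenoxy)cyclopentan-1-one | O=C1CCC[C@H]1Oc1ccc(Br)cc1Br
F4 | step 2 | [2-(2,4-dibromophenoxy)cyclopent-1-en-1-yl]oxy(trimethyl)silane | C[Si](C)(C)OC1=C(Oc2ccc(Br)cc2Br)CCC1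
F5 | step 5 | 2-bromo-3-(2,4-dibromophenoxy)-4-methoxy-1-nitrobenzene | COc1ccc([N+](=O)[O-])c(Br)c1Oc1ccc(Br)cc1Br
F6 | step 5 | 2-bromo-3-(2,4-dibromophenoxy)-4-methoxyaniline | COc1ccc(N)c(Br)c1Oc1ccc(Br)cc1Br
F7 | step 5 | 2,6-dibromo-3-(2,4-dibromophenoxy)-4-methoxyaniline | COc1cc(Br)c(N)c(Br)c1Oc1ccc(Br)cc1Br
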